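**Retrosynthetic overview**
1. Last operations: C15–O desilylation and C8 acylation of the finished tricycle.
2. Key disconnection, C6–C7 and O6–C12 together: a CrCl2-mediated intramolecular allylation of a Z-enal by a 2-(bromomethyl)acrylate, then lactonisation, closes the ten-membered carbocycle and the α-methylene-γ-lactone in one operation and sets C6 and C7.
3. The allyl bromide comes from a C7 aldehyde (Morita–Baylis–Hillman reaction, SN2′ bromination).
4. The 3(2H)-furanone is the first ring: three-component union of a (Z)-β-iodo enal (C4–C6, C15), carbon monoxide (C3) and a tertiary propargylic alcohol (C1, C2, C7–C10), then amine/acid hydration–cyclisation.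
5. C8 and C10 come from a proline aldol and a chelation-controlled ethynylation. Ring order: furanone, then carbocycle and lactone together.

Assumption: atom labels C1–C15 are the germacrane positions of the target (C1 ketone, C3 and C10 joined by the furanone oxygen, C6 lactone oxygen, C8 ester, C11=C13 methylene, C12 lactone carbonyl, C14 methyl, C15 hydroxymethyl); bare numbers are compound numbers.

**Step 1**
Reactants: 1 2-butyne-1,4-diol
Product: 2 4-[(tert-butyldiphenylsilyl)oxy]but-2-yn-1-ol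
Conditions: TBDPSCl (1 equiv), 1 (4 equiv), imidazole, DMF, 0 °C to rt
Reagents that add atoms: tert-butyl(chloro)diphenylsilane, CC(C)(C)[Si](Cl)(c1ccccc1)c1ccccc1
Why: Statistical mono-silylation (silyl ether formation) of the cheap symmetrical diol used in excess differentiates the two oxygens (future C15–O and C6) from the outset; no stereocentre.

**Step 2**
Reactants: 2 4-[(tert-butyldiphenylsilyl)oxy]but-2-yn-1-ol
Product: 4 (2Z)-4-[(tert-butyldiphenylsilyl)oxy]-3-iodobut-2-en-1-ol, via vinylalanate 3 (not isolated)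
Conditions: NaAlH2(OCH2CH2OMe)2, THF, 0 °C; then I2, −78 to 0 °C
Reagents that add atoms: iodine, [I][I]
Why: Hydroxyl-directed trans-hydroalumination of the propargylic alcohol puts aluminium on the distal alkyne carbon in a five-membered alanate, and iodinolysis with retention gives only the (Z)-vinyl iodide, so iodine (future C3 attachment) is cis to the carbinol carbon (future C6) and the C4=C5 geometry of the target is fixed.

**Step 3**
Reactants: 4 (2Z)-4-[(tert-butyldiphenylsilyl)oxy]-3-iodobut-2-en-1-ol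
Product: 5 (2Z)-4-[(tert-butyldiphenylsilyl)oxy]-3-iodobut-2-enal
Conditions: TEMPO (10 mol %), PhI(OAc)2, CH2Cl2, rt
Reagents that add atoms: none
Why: Oxoammonium-catalysed (TEMPO/PhI(OAc)2) oxidation of the primary allylic alcohol is neutral and does not isomerise the Z β-iodo enal, which is used at once.

**Step 4**
Reactants: 6 acetone, 7 2,2-dimethoxyacetaldehyde
Product: 8 (4R)-4-hydroxy-5,5-dimethoxypentan-2-one
Conditions: L-proline (30 mol %), 7 (60 % aq), acetone/DMSO (1:4), rt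
Reagents that add atoms: none
Why: L-Proline-catalysed direct aldol reaction in which the acetone enamine attacks the Re face of the α-branched aldehyde through the hydrogen-bonded List–Houk transition state, setting C8 as R (same sense as with isobutyraldehyde).

**Step 5**
Reactants: 8 (4R)-4-hydroxy-5,5-dimethoxypentan-2-one, 9 ethynylmagnesium bromide
Product: 10 (3R,5R)-6,6-dimethoxy-3-methylhex-1-yne-3,5-diol
Conditions: HC≡CMgBr (3.5 equiv), THF, −78 to −30 °C; aq NH4Cl
Reagents that add atoms: none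
Why: Chelation-controlled Grignard addition (Cram–Reetz 1,3-induction): the magnesium alkoxide of the C8 hydroxyl chelates the ketone in a six-membered ring and the acetylide adds axially, trans to the C8 substituent, giving the 1,3-anti diol (alkynyl in the chain) with C10 R, the minor epimer being removed by chromatography.

**Step 6**
Reactants: 10 (3R,5R)-6,6-dimethoxy-3-methylhex-1-yne-3,5-diol
Product: 11 (3R,5R)-6,6-dimethoxy-3-methyl-5-[(triethylsilyl)oxy]hex-1-yn-3-ol
Conditions: TESCl (1.1 equiv), imidazole, CH2Cl2, −20 to 0 °C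
Reagents that add atoms: chlorotriethylsilane, CC[Si](Cl)(CC)CC
Why: Selective silyl ether formation at the secondary C8 hydroxyl, the hindered tertiary propargylic hydroxyl staying free as the future furanone oxygen.

**Step 7**
Reactants: 11 (3R,5R)-6,6-dimethoxy-3-methyl-5-[(triethylsilyl)oxy]hex-1-yn-3-ol, 5 (2Z)-4-[(tert-butyldiphenylsilyl)oxy]-3-iodobut-2-enal, 12 carbon monoxide
Product: 16 (2Z)-4-[(tert-butyldiphenylsilyl)oxy]-3-{(5R)-5-[(2R)-3,3-dimethoxy-2-(triethylsilyloxy)propyl]-5-methyl-4-oxo-4,5-dihydrofuran-2-yl}but-2-enal, via ynone 13 (not isolated), via enaminone 14 (not isolated), via diketone 15 (not isolated)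
Conditions: PdCl2(PPh3)2 (5 mol %), CuI (2 mol %), i-Pr2NEt, CO (5 bar), THF, rt; then Et2NH, 0 °C; then AcOH/H2O, rt
Reagents that add atoms: water, O
Why: Carbonylative Sonogashira coupling (oxidative addition with retention of the Z geometry, CO insertion, alkynylation) makes CO the C3 carbon of γ-hydroxy ynone 13, conjugate addition of Et2NH and hydrolysis give the α′-hydroxy 1,3-diketone 15, and cyclodehydration through the tertiary hydroxyl closes the 3(2H)-furanone (classical amine-mediated hydration–cyclisation of 4-hydroxy-2-ynones) without touching C8 or C10.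

**Step 8**
Reactants: 16 (2Z)-4-[(tert-butyldiphenylsilyl)oxy]-3-{(5R)-5-[(2R)-3,3-dimethoxy-2-(triethylsilyloxy)propyl]-5-methyl-4-oxo-4,5-dihydrofuran-2-yl}but-2-enal
Product: 18 (2Z)-4-[(tert-butyldiphenylsilyl)oxy]-3-{(5R)-5-methyl-4-oxo-5-[(2R)-3-oxo-2-(triethylsilyloxy)propyl]-4,5-dihydrofuran-2-yl}but-2-enal, via pyridinium salt 17 (not isolated)
Conditions: TESOTf, 2,6-lutidine, CH2Cl2, 0 °C; then H2O, rt
Reagents that add atoms: water, O
Why: Silyl triflate/2,6-lutidine acetal cleavage: ionisation of the dimethyl acetal and capture by lutidine gives an N,O-acetal pyridinium salt that water hydrolyses to the aldehyde under non-acidic conditions, so both silyl ethers, the enal and the C8 stereocentre survive.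

**Step 9**
Reactants: 18 (2Z)-4-[(tert-butyldiphenylsilyl)oxy]-3-{(5R)-5-methyl-4-oxo-5-[(2R)-3-oxo-2-(triethylsilyloxy)propyl]-4,5-dihydrofuran-2-yl}but-2-enal, 19 methyl acrylate
Product: 20 methyl (4R)-5-[(2R)-5-{(2Z)-1-[(tert-butyldiphenylsilyl)oxy]-4-oxobut-2-en-2-yl}-2-methyl-3-oxo-2,3-dihydrofuran-2-yl]-3-hydroxy-2-methylidene-4-[(triethylsilyl)oxy]pentanoate as a mixture of carbinol epimers
Conditions: DABCO (1 equiv), methyl acrylate (10 equiv), MeOH, rt
Reagents that add atoms: none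
Why: Morita–Baylis–Hillman reaction, chemoselective for the electrophilic α-silyloxy aliphatic aldehyde over the hindered β,β-disubstituted conjugated enal; the new carbinol centre need not be controlled because it becomes sp2 in the next step.

**Step 10**
Reactants: 20 methyl (4R)-5-[(2R)-5-{(2Z)-1-[(tert-butyldiphenylsilyl)oxy]-4-oxobut-2-en-2-yl}-2-methyl-3-oxo-2,3-dihydrofuran-2-yl]-3-hydroxy-2-methylidene-4-[(triethylsilyl)oxy]pentanoate
Product: 21 methyl (2Z,4R)-2-(bromomethyl)-5-[(2R)-5-{(2Z)-1-[(tert-butyldiphenylsilyl)oxy]-4-oxobut-2-en-2-yl}-2-methyl-3-oxo-2,3-dihydrofuran-2-yl]-4-[(triethylsilyl)oxy]pent-2-enoate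
Conditions: NBS, Me2S (premixed), CH2Cl2, −20 °C to rt
Reagents that add atoms: N-bromosuccinimide, O=C1CCC(=O)N1Br
Why: Corey–Kim-type activation of the allylic alcohol as an alkoxysulfonium salt and SN2′ displacement by bromide (allylic transposition) give the thermodynamically preferred (Z)-2-(bromomethyl)alk-2-enoate, and premixing NBS with Me2S leaves no free electrophilic bromine for the furanone or the enal.

**Step 11**
Reactants: 21 methyl (2Z,4R)-2-(bromomethyl)-5-[(2R)-5-{(2Z)-1-[(tert-butyldiphenylsilyl)oxy]-4-oxobut-2-en-2-yl}-2-methyl-3-oxo-2,3-dihydrofuran-2-yl]-4-[(triethylsilyl)oxy]pent-2-enoate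
Product: 25 (6R,7R,8R,10R,4Z)-15-[(tert-butyldiphenylsilyl)oxy]-8-hydroxy-1-oxo-3,10-epoxygermacra-2,4,11(13)-trien-12,6-olide, via allylchromium 22 (not isolated), via hydroxy ester 23 (not isolated), via silyl lactone 24 (not isolated)
Conditions: CrCl2 (8 equiv), THF, rt, slow addition (final 2 mM); then 1 M HCl, rt
Reagents that add atoms: none
Why: Intramolecular Nozaki–Hiyama allylation followed by lactonisation forms the ten-membered carbocycle (C6–C7) and the α-methylene-γ-lactone in one operation: the equilibrating σ-allylchromium adds to the enal through a chair Zimmerman–Traxler transition state with C5 and C8 pseudoequatorial (6,7-anti, hence the trans lactone), the C8 stereocentre directs the face (C8–H eclipsing the C7=C11 bond to minimise allylic 1,3-strain, ring tether anti to the forming bond, electron-withdrawing silyloxy group outside) to give 6R,7R, and the chromium alkoxide then closes onto the ester while aqueous acid completes lactonisation and cleaves the TES ether.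

**Step 12**
Reactants: 25 (6R,7R,8R,10R,4Z)-15-[(tert-butyldiphenylsilyl)oxy]-8-hydroxy-1-oxo-3,10-epoxygermacra-2,4,11(13)-trien-12,6-olide, 26 isobutyric anhydride
Product: 27 (6R,7R,8R,10R,4Z)-15-[(tert-butyldiphenylsilyl)oxy]-1-oxo-3,10-epoxygermacra-2,4,11(13)-trien-12,6-olid-8-yl 2-methylpropanoate
Conditions: (i-PrCO)2O, Et3N, DMAP (20 mol %), CH2Cl2, 0 °C to rt
Reagents that add atoms: none
Why: DMAP-catalysed acylation (nucleophilic catalysis) of the only free hydroxyl with retention at C8, tertiary amines being unable to add irreversibly to the α-methylene lactone.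

**Step 13**
Reactants: 27 (6R,7R,8R,10R,4Z)-15-[(tert-butyldiphenylsilyl)oxy]-1-oxo-3,10-epoxygermacra-2,4,11(13)-trien-12,6-olid-8-yl 2-methylpropanoate
Product: 28 (6R,7R,8R,10R,4Z)-15-hydroxy-1-oxo-3,10-epoxygermacra-2,4,11(13)-trien-12,6-olid-8-yl 2-methylpropanoate
Conditions: HF·pyridine, pyridine/THF, 0 °C to rt
Reagents that add atoms: none
Why: Fluoride-mediated cleavage of the primary TBDPS ether under buffered conditions that tolerate the α-methylene lactone, the isobutyrate and the vinylogous ester of the furanone.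

**Compound list**
1 | 2-butyne-1,4-diol | OCC#CCO | starting material
2 | 4-[(tert-butyldiphenylsilyl)oxy]but-2-yn-1-ol | OCC#CCO[Si](c1ccccc1)(c1ccccc1)C(C)(C)C | intermediate
3 | sodium cyclic vinylalanate of 2 (five-membered O–Al–C ring, aluminium on the carbon bearing CH2OTBDPS, two 2-methoxyethoxy ligands) | [Na+].COCCO[Al-]1(OCCOC)OCC=C1CO[Si](c2ccccc2)(c2ccccc2)C(C)(C)C | intermediate (not isolated)
4 | (2Z)-4-[(tert-butyldiphenylsilyl)oxy]-3-iodobut-2-en-1-ol | OC/C=C(/CO[Si](c1ccccc1)(c1ccccc1)C(C)(C)C)I | intermediate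
5 | (2Z)-4-[(tert-butyldiphenylsilyl)oxy]-3-iodobut-2-enal | O=C/C=C(/CO[Si](c1ccccc1)(c1ccccc1)C(C)(C)C)I | intermediate
6 | acetone | CC(C)=O | starting material
7 | 2,2-dimethoxyacetaldehyde | COC(OC)C=O | starting material
8 | (4R)-4-hydroxy-5,5-dimethoxypentan-2-one | CC(=O)C[C@@H](O)C(OC)OC | intermediate
9 | ethynylmagnesium bromide | C#C[Mg]Br | starting material
10 | (3R,5R)-6,6-dimethoxy-3-methylhex-1-yne-3,5-diol | C#C[C@](C)(O)C[C@@H](O)C(OC)OC | intermediate
11 | (3R,5R)-6,6-dimethoxy-3-methyl-5-[(triethylsilyl)oxy]hex-1-yn-3-ol | C#C[C@](C)(O)C[C@@H](O[Si](CC)(CC)CC)C(OC)OC | intermediate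
12 | carbon monoxide | [C-]#[O+] | starting material
13 | (2Z,7R,9R)-3-{[(tert-butyldiphenylsilyl)oxy]methyl}-7-hydroxy-10,10-dimethoxy-7-methyl-4-oxo-9-[(triethylsilyl)oxy]dec-2-en-5-ynal | O=C/C=C(/CO[Si](c1ccccc1)(c1ccccc1)C(C)(C)C)C(=O)C#C[C@](C)(O)C[C@@H](O[Si](CC)(CC)CC)C(OC)OC | intermediate (not isolated)
14 | (2Z,7R,9R)-3-{[(tert-butyldiphenylsilyl)oxy]methyl}-6-(diethylamino)-7-hydroxy-10,10-dimethoxy-7-methyl-4-oxo-9-[(triethylsilyl)oxy]deca-2,5-dienal (enamine geometry not defined) | O=C/C=C(/CO[Si](c1ccccc1)(c1ccccc1)C(C)(C)C)C(=O)C=C(N(CC)CC)[C@](C)(O)C[C@@H](O[Si](CC)(CC)CC)C(OC)OC | intermediate (not isolated)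
15 | (2Z,7R,9R)-3-{[(tert-butyldiphenylsilyl)oxy]methyl}-7-hydroxy-10,10-dimethoxy-7-methyl-4,6-dioxo-9-[(triethylsilyl)oxy]dec-2-enal | O=C/C=C(/CO[Si](c1ccccc1)(c1ccccc1)C(C)(C)C)C(=O)CC(=O)[C@](C)(O)C[C@@H](O[Si](CC)(CC)CC)C(OC)OC | intermediate (not isolated)
16 | (2Z)-4-[(tert-butyldiphenylsilyl)oxy]-3-{(5R)-5-[(2R)-3,3-dimethoxy-2-(triethylsilyloxy)propyl]-5-methyl-4-oxo-4,5-dihydrofuran-2-yl}but-2-enal | O=C/C=C(/CO[Si](c1ccccc1)(c1ccccc1)C(C)(C)C)C2=CC(=O)[C@@](C)(C[C@@H](O[Si](CC)(CC)CC)C(OC)OC)O2 | intermediate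
17 | N,O-acetal pyridinium triflate of 16 (one acetal methoxy replaced by 2,6-dimethylpyridinium-1-yl; new centre not defined) | O=C/C=C(/CO[Si](c1ccccc1)(c1ccccc1)C(C)(C)C)C2=CC(=O)[C@@](C)(C[C@@H](O[Si](CC)(CC)CC)C(OC)[n+]3c(C)cccc3C)O2.[O-]S(=O)(=O)C(F)(F)F | intermediate (not isolated)
18 | (2Z)-4-[(tert-butyldiphenylsilyl)oxy]-3-{(5R)-5-methyl-4-oxo-5-[(2R)-3-oxo-2-(triethylsilyloxy)propyl]-4,5-dihydrofuran-2-yl}but-2-enal | O=C/C=C(/CO[Si](c1ccccc1)(c1ccccc1)C(C)(C)C)C2=CC(=O)[C@@](C)(C[C@@H](O[Si](CC)(CC)CC)C=O)O2 | intermediate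
19 | methyl acrylate | C=CC(=O)OC | starting material
20 | methyl (4R)-5-[(2R)-5-{(2Z)-1-[(tert-butyldiphenylsilyl)oxy]-4-oxobut-2-en-2-yl}-2-methyl-3-oxo-2,3-dihydrofuran-2-yl]-3-hydroxy-2-methylidene-4-[(triethylsilyl)oxy]pentanoate (carbinol epimers) | O=C/C=C(/CO[Si](c1ccccc1)(c1ccccc1)C(C)(C)C)C2=CC(=O)[C@@](C)(C[C@@H](O[Si](CC)(CC)CC)C(O)C(=C)C(=O)OC)O2 | intermediate
21 | methyl (2Z,4R)-2-(bromomethyl)-5-[(2R)-5-{(2Z)-1-[(tert-butyldiphenylsilyl)oxy]-4-oxobut-2-en-2-yl}-2-methyl-3-oxo-2,3-dihydrofuran-2-yl]-4-[(triethylsilyl)oxy]pent-2-enoate | O=C/C=C(/CO[Si](c1ccccc1)(c1ccccc1)C(C)(C)C)C2=CC(=O)[C@@](C)(C[C@@H](O[Si](CC)(CC)CC)/C=C(\CBr)C(=O)OC)O2 | intermediate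
22 | σ-allylchromium dichloride from 21 (CrCl2 unit on C13 in place of bromine; C7=C11 geometry equilibrating; C8 and C10 as in 21) | O=C/C=C(/CO[Si](c1ccccc1)(c1ccccc1)C(C)(C)C)C2=CC(=O)[C@@](C)(C[C@@H](O[Si](CC)(CC)CC)C=C(C[Cr](Cl)Cl)C(=O)OC)O2 | intermediate (not isolated)
23 | macrocyclic seco-lactone: methyl 2-(ten-membered carbocycle C7-yl)acrylate with free C6 hydroxyl, 8-O-TES and 15-O-TBDPS, present as its chromium alkoxide; C6, C7, C8, C10 arranged as in 25 | C=C(C(=O)OC)[C@H]1[C@H](O)/C=C(/CO[Si](c3ccccc3)(c3ccccc3)C(C)(C)C)C2=CC(=O)[C@@](C)(C[C@H]1O[Si](CC)(CC)CC)O2 | intermediate (not isolated)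
24 | 8-O-triethylsilyl ether of 25 (same spatial arrangement at C6, C7, C8, C10) | C=C1C(=O)O[C@@H]2/C=C(/CO[Si](c4ccccc4)(c4ccccc4)C(C)(C)C)C3=CC(=O)[C@@](C)(C[C@@H](O[Si](CC)(CC)CC)[C@@H]12)O3 | intermediate (not isolated)
25 | (6R,7R,8R,10R,4Z)-15-[(tert-butyldiphenylsilyl)oxy]-8-hydroxy-1-oxo-3,10-epoxygermacra-2,4,11(13)-trien-12,6-olide | C=C1C(=O)O[C@@H]2/C=C(/CO[Si](c4ccccc4)(c4ccccc4)C(C)(C)C)C3=CC(=O)[C@@](C)(C[C@@H](O)[C@@H]12)O3 | intermediate
26 | isobutyric anhydride | CC(C)C(=O)OC(=O)C(C)C | starting material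
27 | (6R,7R,8R,10R,4Z)-15-[(tert-butyldiphenylsilyl)oxy]-1-oxo-3,10-epoxygermacra-2,4,11(13)-trien-12,6-olid-8-yl 2-methylpropanoate | C=C1C(=O)O[C@@H]2/C=C(/CO[Si](c4ccccc4)(c4ccccc4)C(C)(C)C)C3=CC(=O)[C@@](C)(C[C@@H](OC(=O)C(C)C)[C@@H]12)O3 | intermediate
28 | (6R,7R,8R,10R,4Z)-15-hydroxy-1-oxo-3,10-epoxygermacra-2,4,11(13)-trien-12,6-olid-8-yl 2-methylpropanoate (CNP0176924.3) | C=C1C(=O)O[C@@H]2/C=C(/CO)C3=CC(=O)[C@@](C)(C[C@@H](OC(=O)C(C)C)[C@@H]12)O3 | target

**Step count and risks**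
Total step count: 13 (steps 1–3 make iodo-enal 5; steps 4–13 are the main line).
Longest linear sequence: 10 steps (steps 4–13, from acetone 6 and aldehyde 7).

Most likely to fail, in order:

Step 11 (ring closure onto the furanone-bridged seco-aldehyde, and the C6/C7 outcome). If CrCl2 gives no ring or the wrong diastereomer, the nucleophile is changed from a metal allyl (closed transition state) to an allylsilane (open, Lewis-acid-mediated transition state). The fallback sets out from dialdehyde 18 and bypasses steps 9 and 10. Chemoselective Wittig olefination of the C7 aldehyde with Ph3P=C(CO2Me)CH2SiMe3 gives the allylsilane methyl (2Z,4R)-5-[(2R)-5-{(2Z)-1-[(tert-butyldiphenylsilyl)oxy]-4-oxobut-2-en-2-yl}-2-methyl-3-oxo-2,3-dihydrofuran-2-yl]-4-[(triethylsilyl)oxy]-2-[(trimethylsilyl)methyl]pent-2-enoate F1. Intramolecular Hosomi–Sakurai cyclisation of F1 (BF3·OEt2, CH2Cl2, −78 °C, high dilution), then p-TsOH to lactonise and remove the TES group, comes back to the route at 25.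

Step 7 (three-component carbonylation with the sensitive Z iodo-enal; direct coupling without CO, or Z/E erosion at the ynone stage). The fallback introduces CO separately and sets out from iodo alcohol 4 and alkyne 11. Cyclocarbonylation of 4 (PdCl2(PPh3)2, CO, Et3N, THF) gives the butenolide 3-{[(tert-butyldiphenylsilyl)oxy]methyl}furan-2(5H)-one F2. The dilithio derivative of 11 (n-BuLi, THF, −78 °C) adds to the lactone carbonyl to give the alkynyl lactol 3-{[(tert-butyldiphenylsilyl)oxy]methyl}-2-{(3R,5R)-3-hydroxy-6,6-dimethoxy-3-methyl-5-[(triethylsilyl)oxy]hex-1-yn-1-yl}-2,5-dihydrofuran-2-ol F3, the ring tautomer of the Z hydroxy ynone. MnO2 oxidation of the open form comes back to the route at ynone 13, which is then isolated and taken through the Et2NH and aqueous acid stages of step 7 to 16.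

Step 9 (slow Morita–Baylis–Hillman reaction on a hindered α-silyloxy aldehyde, with possible C8 epimerisation or attack on the enal under prolonged DABCO). The fallback builds the acrylate by aldol addition and selenoxide elimination and sets out from 18. Mukaiyama aldol with the trimethylsilyl ketene acetal of methyl 3-(phenylselanyl)propanoate (BF3·OEt2, CH2Cl2, −78 °C) gives the β-hydroxy selenide methyl (4R)-5-[(2R)-5-{(2Z)-1-[(tert-butyldiphenylsilyl)oxy]-4-oxobut-2-en-2-yl}-2-methyl-3-oxo-2,3-dihydrofuran-2-yl]-3-hydroxy-2-[(phenylselanyl)methyl]-4-[(triethylsilyl)oxy]pentanoate F4. Oxidation (H2O2, pyridine, 0 °C) and syn-elimination of the selenoxide come back to the route at 20.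

**Further compounds**
F1 | step 11 | methyl (2Z,4R)-5-[(2R)-5-{(2Z)-1-[(tert-butyldiphenylsilyl)oxy]-4-oxobut-2-en-2-yl}-2-methyl-3-oxo-2,3-dihydrofuran-2-yl]-4-[(triethylsilyl)oxy]-2-[(trimethylsilyl)methyl]pent-2-enoate | O=C/C=C(/CO[Si](c1ccccc1)(c1ccccc1)C(C)(C)C)C2=CC(=O)[C@@](C)(C[C@@H](O[Si](CC)(CC)CC)/C=C(\C[Si](C)(C)C)C(=O)OC)O2
F2 | step 7 | 3-{[(tert-butyldiphenylsilyl)oxy]methyl}furan-2(5H)-one | O=C1OCC=C1CO[Si](c2ccccc2)(c2ccccc2)C(C)(C)C
F3 | step 7 | 3-{[(tert-butyldiphenylsilyl)oxy]methyl}-2-{(3R,5R)-3-hydroxy-6,6-dimethoxy-3-methyl-5-[(triethylsilyl)oxy]hex-1-yn-1-yl}-2,5-dihydrofuran-2-ol (hemiketal epimers) | OC1(C#C[C@](C)(O)C[C@@H](O[Si](CC)(CC)CC)C(OC)OC)OCC=C1CO[Si](c2ccccc2)(c2ccccc2)C(C)(C)C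
F4 | step 9 | methyl (4R)-5-[(2R)-5-{(2Z)-1-[(tert-butyldiphenylsilyl)oxy]-4-oxobut-2-en-2-yl}-2-methyl-3-oxo-2,3-dihydrofuran-2-yl]-3-hydroxy-2-[(phenylselanyl)methyl]-4-[(triethylsilyl)oxy]pentanoate (epimers at the two new centres) | O=C/C=C(/CO[Si](c1ccccc1)(c1ccccc1)C(C)(C)C)C2=CC(=O)[C@@](C)(C[C@@H](O[Si](CC)(CC)CC)C(O)C(C[Se]c3ccccc3)C(=O)OC)O2
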